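## Structural features

The target 18 is a flavonol: an aromatic ring A fused along C4a–C8a to a 4-pyranone ring C (O1, C2, C3, C4), with an unsubstituted phenyl ring B on C2. Every ring-A carbon except C6 carries a different oxygen function: a free hydroxyl at C5 hydrogen-bonded to the C4 carbonyl, a methyl ether at C7 and a butanoate ester at C8. Ring C carries an enolic hydroxyl at C3. There is no stereocentre, so only regiochemistry and the order of events need control. The fragile parts are the aryl butanoate (lost to hydroxide, alkoxide or organometallic reagents), the para-related C5/C8 oxygens (a hydroquinone that oxidises easily once both are free) and the flavonol enol. The real difficulty is to tell four oxygen functions apart on a contiguously 5,7,8-trioxygenated ring and to bring the ester in late. The key step exploits the 2,3,5-trioxygenated phenoxy ring that becomes ring A: the future C4a is its only unsubstituted carbon ortho to O1, and it is also ortho to the C5 oxygen and para to the C7 oxygen, so an acyl carbon C4 tethered through O1–C2=C3 can close ring C only there. After closure the C5 methyl ether sits peri to C4=O and can be removed by chelation, while the C7 methyl ether cannot.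

## Logic of the disconnections

**18 to 17.** The O–CH3 bond on the C5 oxygen is restored. The peri ether is the only one that can chelate to the C4 carbonyl, so both ring-A ether oxygens can be carried as methyl ethers from the start. The forward cleavage must spare the C7 ether and the C8 ester.

**17 to 15 (through 16).** The C3–O bond is cut. A flavone C2=C3 bond can be epoxidised by a neutral dioxirane and the epoxide isomerised to the enol by acid. This reduces ring C to a plain flavone, which needs no pre-oxygenated three-carbon unit. The forward oxidation requires that no free phenol is present and that the ester is tolerated.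

**15 to 13 and 14.** The acyl C–O bond of the ester is cut. The labile group is attached when the C8 hydroxyl is the only hydroxyl in the molecule, so no selectivity problem arises. The demand is that C3 and C5 are not yet free.

**13 to 12.** The O–CH2Ph bond on the C8 oxygen is restored. Benzyl is orthogonal to the methyl ethers and leaves under neutral hydrogenolysis. The forward step must not reduce the C2=C3 bond.

**12 to 10 (through 11).** The C4–C4a bond is cut, which opens ring C. The retron is an aryl ketone ortho to an aryl ether oxygen on a ring with one free ortho carbon. The bicyclic core becomes a monocyclic aryl enol ether acid. The forward acylation must be mild enough to keep the benzyl ether. The free acid is chosen over an ester so that metal-free anhydride activation is possible.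

**10 to 7 and 8 (through 9).** The O1–C2 bond is cut, together with the ethyl ester. A phenoxide adds to the β-carbon of an alkynoate, so the whole C2–C3–C4 unit with ring B comes from 8 in one operation. The enol-ether geometry need not be controlled.

**7 to 6, then to 4 and 5.** The acetal O–C bond on the future O1 and the O–CH2Ph bond on the future C8 oxygen are cut. The two adjacent oxygens are distinguished by the order in which they appear. The mask on the first must not migrate to the second, which is why an acetal is used and not an acyl or silyl group.

**4 to 2 (through 3), then to 1.** The aryl C–O bond of the future C8 oxygen is traced back to an aryl C–CHO bond. The 1,2,3,5-tetraoxygenated pattern thus comes from a commercial trioxygenated benzaldehyde. The forward oxidation must make the aryl group migrate, which the three donor oxygens ensure.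

## Other disconnections considered

**Alternative 1:** The cut is the C4a–C8a bond, with ring A unfolded into a linear chain. In the forward step the tetraketo ester A1 would be treated with base; the enolate of its C6 methylene attacks the ester carbonyl, alkoxide is lost and the ring aromatises to the triketone A2.
- In its favour: ring A arises in one aromatisation-driven step, and the C3 oxygen is already in place as a benzyl ether. On that point it is better than the chosen plan, which must oxidise C3 late.
- Against it: A2 has no oxygen at the future C8 and three free phenols. Ring C would still have to be closed, the C7 hydroxyl methylated selectively, and C8 hydroxylated para to the C5 hydroxyl (an Elbs persulfate oxidation, typically inefficient).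
- Mechanistically, the result depends on which enolate of a poly-enolisable chain reacts. An aldol folding to a resorcylate and retro-Claisen cleavage next to the benzyloxy carbon compete. The chosen plan fixes regiochemistry by substitution.
- Step economy is expected to be worse, because A1 needs several steps and the endgame is longer.

**Alternative 2:** The cut is the O1–C2 bond, with an iodine placed on C3. In the forward step an iodonium source activates the alkyne of ynone A3, an ortho methoxy oxygen attacks the phenyl-bearing carbon in 6-endo fashion, and the oxonium ion loses its methyl group to halide, giving the 3-iodoflavone A4.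
- In its favour: A3 comes in one acylation from a symmetric trimethoxyarene, so the bicyclic core is reached in two steps. This is better than the chosen plan on steps to the core.
- The C3 iodide is a handle for the C3 oxygen, which equals or betters a late epoxidation. The peri demethylation is the same in both plans.
- Against it: A4 has no C8 oxygen. A later oxidation would have to choose C8 over C6 in the presence of the C3 iodide, and the iodonium source can also attack the electron-rich ring A.
- Starting from a tetraoxygenated arene would break the symmetry and raise new regiochemical questions in the acylation. The chosen plan carries the C8 oxygen from the first steps, so its overall step count should be no worse.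

**Alternative 3:** The cut is the C4a–C5 bond, with ring A built from a four-carbon cyclobutenone unit on a preformed pyranone. In the forward step, heating the cyclobutenone A5 causes 4π ring opening to a dienylketene (hydroxyl rotating outward). A 6π closure of the ketene carbon onto pyranone C5 and tautomerisation then give the hydroquinone A6.
- In its favour: A6 has the whole oxygen pattern already differentiated (free C5 and C8 hydroxyls, C7 methyl ether, C3 benzyl ether). Only selective acylation of the non-chelated C8 hydroxyl and hydrogenolysis would remain.
- On differentiation and on the number of steps after the key step it is better than the chosen plan. It needs neither a C3 oxidation nor a demethylation.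
- Against it: A5 requires a 6-metallated pyranone to add 1,2 to a semisquarate. Pyranones are prone to conjugate addition and ring opening.
- The electrocyclisation onto an electron-poor pyranone double bond is less established than onto arenes, and A6 is an air-sensitive hydroquinone.
- The two building blocks each cost several steps, so the total is unlikely to be lower. The key step would also rest on weaker precedent than a Friedel–Crafts closure onto a trioxygenated arene.

Key step: step 6

Remark on the chemistry: the target is achiral. Compounds 9 and 10 are drawn as the Z isomers expected from anti addition; geometric purity is not required because both geometries are expected to converge in step 6.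

## Route

Step 1
Reactants: 1 2-hydroxy-4,6-dimethoxybenzaldehyde
Product: 2 2,4-dimethoxy-6-(methoxymethoxy)benzaldehyde
Conditions: MOMCl, iPr2NEt, CH2Cl2, 0 °C → rt
Reagents that add atoms: chloromethyl methyl ether, COCCl
Why: Williamson-type O-alkylation of the phenol by the chloromethyl ether should be clean even though the hydroxyl is hydrogen-bonded to the aldehyde. An acetal mask cannot migrate to the neighbouring oxygen created in step 2 (an acyl or silyl group could), and it later leaves under acid that spares benzyl and methyl ethers.

Step 2
Reactants: 2 2,4-dimethoxy-6-(methoxymethoxy)benzaldehyde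
Product: 4 2,4-dimethoxy-6-(methoxymethoxy)phenol, via aryl formate 3 (not isolated)
Conditions: mCPBA, CH2Cl2, 0 °C → rt; aq. NaHCO3/Na2S2O3 wash; then K2CO3 (cat.), MeOH, 0 °C, under N2
Reagents that add atoms: 3-chloroperoxybenzoic acid, OOC(=O)c1cccc(Cl)c1
Why: Baeyer–Villiger (Dakin-type) oxidation: the peracid adds to the aldehyde and the 2,4,6-trioxygenated aryl group migrates to oxygen in preference to hydrogen, giving formate 3, which mild methanolysis cleaves. A peracid is used because the alkaline peroxide Dakin reaction needs a free ortho or para hydroxyl, which is masked here; 4 is air-sensitive and is taken on directly.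

Step 3
Reactants: 4 2,4-dimethoxy-6-(methoxymethoxy)phenol; 5 benzyl bromide
Product: 6 2-(benzyloxy)-1,5-dimethoxy-3-(methoxymethoxy)benzene
Conditions: K2CO3, DMF, rt, under N2
Reagents that add atoms: none
Why: Williamson ether synthesis (SN2 of the phenoxide on the benzylic bromide) at the only acidic site. The benzyl group lands on the oxygen that becomes the C8 oxygen and also blocks that ortho carbon for step 6.

Step 4
Reactants: 6 2-(benzyloxy)-1,5-dimethoxy-3-(methoxymethoxy)benzene
Product: 7 2-(benzyloxy)-3,5-dimethoxyphenol
Conditions: HCl (cat.), MeOH, 45 °C
Reagents that add atoms: none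
Why: Acid-catalysed acetal exchange removes the methoxymethyl group as dimethoxymethane; methanol traps the formaldehyde equivalent so the electron-rich ring is not alkylated. Aryl benzyl and methyl ethers are stable to dilute methanolic acid.

Step 5
Reactants: 7 2-(benzyloxy)-3,5-dimethoxyphenol; 8 ethyl 3-phenylprop-2-ynoate
Product: 10 (Z)-3-[2-(benzyloxy)-3,5-dimethoxyphenoxy]-3-phenylprop-2-enoic acid, via ethyl ester 9 (not isolated)
Conditions: K2CO3 (0.3 equiv), DMF, 80 °C; then LiOH, THF/H2O, rt; then 1 M HCl to pH 3, 0 °C
Reagents that add atoms: lithium hydroxide, [Li+].[OH-]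
Why: Base-catalysed oxa-Michael addition: the phenoxide adds to the phenyl-bearing alkyne carbon β to the ester, and anti protonation gives mainly the Z enol ether 9. Saponification in the same flask (acyl–oxygen cleavage by hydroxide) gives acid 10; cold, brief acidification protects the enol ether.

Step 6
Reactants: 10 (Z)-3-[2-(benzyloxy)-3,5-dimethoxyphenoxy]-3-phenylprop-2-enoic acid
Product: 12 8-(benzyloxy)-5,7-dimethoxy-2-phenyl-4H-chromen-4-one, via mixed anhydride 11 (not isolated)
Conditions: (CF3CO)2O, CH2Cl2 (0.02 M), 0 °C → rt
Reagents that add atoms: none
Why: Trifluoroacetic anhydride should convert the acid into mixed anhydride 11, whose acyl carbon (C4) is released as a vinylogous acylium ion stabilised by the enol-ether oxygen. This electrophile attacks C4a, the ring carbon ortho to O1, giving an arenium ion stabilised by O1 and the C5 methoxy (ortho) and by the C7 methoxy (para), which then loses a proton. The closest known reaction type is the intramolecular Friedel–Crafts acylation of 3-aryloxycinnamic acids to flavones, here with mixed-anhydride activation. Ring C closes as a six-membered ring by electrophilic aromatic substitution with the C=O bond exocyclic to the forming ring (6-exo), making only the C4–C4a bond. No stereocentre is created; only the Z acid can reach the ring, and any E isomer is expected to equilibrate through the C3-protonated oxocarbenium ion in the acid that the reaction liberates. The step needs regioselectivity between the two carbons ortho to O1, which the substrate secures because the other one carries the benzyloxy group, while the carbon between the two methoxy groups is out of reach of the tether. It also needs acylation to outrun benzyl-ether cleavage, which metal-free activation at 0 °C is chosen to secure.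

Step 7
Reactants: 12 8-(benzyloxy)-5,7-dimethoxy-2-phenyl-4H-chromen-4-one
Product: 13 8-hydroxy-5,7-dimethoxy-2-phenyl-4H-chromen-4-one
Conditions: H2 (1 atm), Pd/C, EtOAc/MeOH, rt
Reagents that add atoms: none
Why: Heterogeneous hydrogenolysis of the aryl benzyl ether. The vinylogous-ester C2=C3 bond of a flavone is reduced much more slowly than a benzylic C–O bond is cleaved, so the reaction is stopped after one equivalent of hydrogen.

Step 8
Reactants: 13 8-hydroxy-5,7-dimethoxy-2-phenyl-4H-chromen-4-one; 14 butanoyl chloride
Product: 15 5,7-dimethoxy-4-oxo-2-phenyl-4H-chromen-8-yl butanoate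
Conditions: Et3N, DMAP (cat.), CH2Cl2, 0 °C
Reagents that add atoms: none
Why: DMAP-catalysed nucleophilic acyl substitution at the only free hydroxyl in the molecule, so no regiochemical question arises. The ester is introduced only now because every earlier step would have destroyed it.

Step 9
Reactants: 15 5,7-dimethoxy-4-oxo-2-phenyl-4H-chromen-8-yl butanoate
Product: 17 3-hydroxy-5,7-dimethoxy-4-oxo-2-phenyl-4H-chromen-8-yl butanoate, via flavone epoxide 16 (not isolated)
Conditions: DMDO, acetone/CH2Cl2, 0 °C → rt; then pTsOH (cat.), CH2Cl2, rt
Reagents that add atoms: dimethyldioxirane, CC1(C)OO1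
Why: Concerted oxygen transfer from the neutral dioxirane to the flavone C2=C3 bond gives racemic epoxide 16; catalytic acid opens its C2–O bond with help from O1, and loss of H3 gives the enol, which is the known dioxirane route from flavones to flavonols. The two stereocentres of 16 are transient and vanish in 17; the ester and methyl ethers tolerate the oxidant, and no free phenol is present to be oxidised.

Step 10
Reactants: 17 3-hydroxy-5,7-dimethoxy-4-oxo-2-phenyl-4H-chromen-8-yl butanoate
Product: 18 3,5-dihydroxy-7-methoxy-4-oxo-2-phenyl-4H-chromen-8-yl butanoate
Conditions: BCl3, CH2Cl2, −78 → 0 °C; then H2O, 0 °C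
Reagents that add atoms: none
Why: Chelation-controlled ether cleavage: boron binds the C4 carbonyl and the peri C5 methoxy oxygen in a six-membered chelate and chloride removes the methyl group by SN2, a selectivity well known for 5-methoxyflavones. The C7 methyl ether has no such assistance, and the aryl ester is expected to survive at low temperature with a cold quench.

## Compound list

1 | 2-hydroxy-4,6-dimethoxybenzaldehyde | COc1cc(O)c(C=O)c(OC)c1 | starting material
2 | 2,4-dimethoxy-6-(methoxymethoxy)benzaldehyde | COCOc1cc(OC)cc(OC)c1C=O | intermediate
3 | 2,4-dimethoxy-6-(methoxymethoxy)phenyl formate | COCOc1cc(OC)cc(OC)c1OC=O | intermediate (not isolated)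
4 | 2,4-dimethoxy-6-(methoxymethoxy)phenol | COCOc1cc(OC)cc(OC)c1O | intermediate
5 | benzyl bromide | BrCc1ccccc1 | starting material
6 | 2-(benzyloxy)-1,5-dimethoxy-3-(methoxymethoxy)benzene | COCOc1cc(OC)cc(OC)c1OCc1ccccc1 | intermediate
7 | 2-(benzyloxy)-3,5-dimethoxyphenol | COc1cc(O)c(OCc2ccccc2)c(OC)c1 | intermediate
8 | ethyl 3-phenylprop-2-ynoate | CCOC(=O)C#Cc1ccccc1 | starting material
9 | ethyl (Z)-3-[2-(benzyloxy)-3,5-dimethoxyphenoxy]-3-phenylprop-2-enoate | CCOC(=O)/C=C(\Oc1cc(OC)cc(OC)c1OCc1ccccc1)c1ccccc1 | intermediate (not isolated)
10 | (Z)-3-[2-(benzyloxy)-3,5-dimethoxyphenoxy]-3-phenylprop-2-enoic acid | OC(=O)/C=C(\Oc1cc(OC)cc(OC)c1OCc1ccccc1)c1ccccc1 | intermediate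
11 | (Z)-3-[2-(benzyloxy)-3,5-dimethoxyphenoxy]-3-phenylprop-2-enoic trifluoroacetic anhydride | FC(F)(F)C(=O)OC(=O)/C=C(\Oc1cc(OC)cc(OC)c1OCc1ccccc1)c1ccccc1 | intermediate (not isolated)
12 | 8-(benzyloxy)-5,7-dimethoxy-2-phenyl-4H-chromen-4-one | COc1cc(OC)c2c(=O)cc(-c3ccccc3)oc2c1OCc1ccccc1 | intermediate
13 | 8-hydroxy-5,7-dimethoxy-2-phenyl-4H-chromen-4-one | COc1cc(OC)c2c(=O)cc(-c3ccccc3)oc2c1O | intermediate
14 | butanoyl chloride | CCCC(=O)Cl | starting material
15 | 5,7-dimethoxy-4-oxo-2-phenyl-4H-chromen-8-yl butanoate | CCCC(=O)Oc1c(OC)cc(OC)c2c(=O)cc(-c3ccccc3)oc12 | intermediate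
16 | 4,6-dimethoxy-7-oxo-1a-phenyl-1a,7a-dihydro-7H-oxireno[2,3-b]chromen-3-yl butanoate (the 2,3-epoxide of 15; racemic, cis-fused, one enantiomer drawn) | CCCC(=O)Oc1c(OC)cc(OC)c2C(=O)[C@@H]3O[C@]3(c4ccccc4)Oc12 | intermediate (not isolated)
17 | 3-hydroxy-5,7-dimethoxy-4-oxo-2-phenyl-4H-chromen-8-yl butanoate | CCCC(=O)Oc1c(OC)cc(OC)c2c(=O)c(O)c(-c3ccccc3)oc12 | intermediate
18 | 3,5-dihydroxy-7-methoxy-4-oxo-2-phenyl-4H-chromen-8-yl butanoate | CCCC(=O)Oc1c(OC)cc(O)c2c(=O)c(O)c(-c3ccccc3)oc12 | target

## Step count and least certain steps

Total step count: 10. Longest linear sequence: 10 steps (1 to 18); 5, 8 and 14 enter as purchased partners.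

**Step 6 (key step).** The acyl carbon of a vinylogous carbonate is a weak electrophile, so ring closure may be slow. Acid-promoted cleavage of the enol-ether C–O bond, or loss or migration of the benzyl group on the electron-rich ring, could then overtake it; intermolecular acylation is a further risk at higher concentration. The fallback sets out from 7 and comes back at 12, closing ring C through O1–C2 instead. Magnesium-mediated ortho-formylation of 7 (MgCl2, Et3N, paraformaldehyde, MeCN, reflux) can only reach the single free ortho carbon and would give 3-(benzyloxy)-2-hydroxy-4,6-dimethoxybenzaldehyde F1. Excess lithium phenylacetylide (THF, −78 → 0 °C) would give racemic 1-[3-(benzyloxy)-2-hydroxy-4,6-dimethoxyphenyl]-3-phenylprop-2-yn-1-ol F2. MnO2 in CH2Cl2 would oxidise it to 1-[3-(benzyloxy)-2-hydroxy-4,6-dimethoxyphenyl]-3-phenylprop-2-yn-1-one F3. Diethylamine in ethanol would then promote 6-endo oxa-Michael closure of F3 to 12.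

**Step 2.** The very electron-rich ring and the phenol it produces may be oxidised further towards quinones, or hydrogen migration may compete and give the carboxylic acid. The fallback sets out from 1 and comes back at 4. The free hydroxy aldehyde 1 is the substrate class for which the alkaline Dakin oxidation (H2O2, NaOH, degassed H2O/THF, 0 °C) is made, and it would give 3,5-dimethoxybenzene-1,2-diol F4. Mono-protection with one equivalent of MOMCl and iPr2NEt is expected to go to the more acidic, less hindered hydroxyl (meta to both methoxy groups), giving 4. The regiochemistry of this protection would have to be confirmed before continuing.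

**Step 5.** During saponification, hydroxide may add at C3 and expel the phenoxide (addition–elimination, in effect a retro-oxa-Michael), and the enol ether may hydrolyse on acidification; the addition to an internal alkynoate may also be sluggish. The fallback sets out from 7 and comes back at 10 and avoids hydroxide altogether. Prop-2-en-1-yl 3-phenylprop-2-ynoate F5 (from 3-phenylprop-2-ynoic acid, prop-2-en-1-ol, DCC and DMAP) would be added to 7 under the same carbonate conditions. This would give prop-2-en-1-yl (Z)-3-[2-(benzyloxy)-3,5-dimethoxyphenoxy]-3-phenylprop-2-enoate F6. The allyl ester would be removed under neutral conditions by zerovalent palladium, Pd(PPh3)4, with morpholine in THF at rt.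

**Step 9.** Epoxidation of the electron-poor C2=C3 bond may be slow enough for oxidation of ring A to compete, and the epoxide may be opened by water, or ring-contract, and not isomerise to the enol. The fallback sets out from 12 and comes back at 18, hydroxylating C3 by an anionic route before the ester is present.
- LDA (THF, −78 °C), then B(OMe)3, then H2O2/AcOH would give 8-(benzyloxy)-3-hydroxy-5,7-dimethoxy-2-phenyl-4H-chromen-4-one F7.
- MOMCl and iPr2NEt would give 8-(benzyloxy)-5,7-dimethoxy-3-(methoxymethoxy)-2-phenyl-4H-chromen-4-one F8.
- H2 over Pd/C would give 8-hydroxy-5,7-dimethoxy-3-(methoxymethoxy)-2-phenyl-4H-chromen-4-one F9.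
- Acylation with 14 (Et3N, DMAP) would give 5,7-dimethoxy-3-(methoxymethoxy)-4-oxo-2-phenyl-4H-chromen-8-yl butanoate F10.
- BCl3 (CH2Cl2, −78 → 0 °C) would remove the acetal and the peri methyl group together to give 18.

**Step 10.** The aryl butanoate may be cleaved, or demethylation may stall because boron is held in a chelate between the C3 oxygen and the carbonyl; excess reagent or warming could also attack the C7 ether. The fallback sets out from 15 and comes back at 18 by inverting the last two operations. BCl3 on 15, where only the peri methoxy group can chelate, would give 5-hydroxy-7-methoxy-4-oxo-2-phenyl-4H-chromen-8-yl butanoate F11. DMDO followed by catalytic pTsOH would then give 18 through the racemic epoxide 6-hydroxy-4-methoxy-7-oxo-1a-phenyl-1a,7a-dihydro-7H-oxireno[2,3-b]chromen-3-yl butanoate F12, which would not be isolated. The chelated C5 hydroxyl is expected to be deactivated towards the oxidant.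

## Further compounds

F1 | step 6 | 3-(benzyloxy)-2-hydroxy-4,6-dimethoxybenzaldehyde | COc1cc(OC)c(C=O)c(O)c1OCc1ccccc1
F2 | step 6 | 1-[3-(benzyloxy)-2-hydroxy-4,6-dimethoxyphenyl]-3-phenylprop-2-yn-1-ol (racemic) | COc1cc(OC)c(C(O)C#Cc2ccccc2)c(O)c1OCc1ccccc1
F3 | step 6 | 1-[3-(benzyloxy)-2-hydroxy-4,6-dimethoxyphenyl]-3-phenylprop-2-yn-1-one | COc1cc(OC)c(C(=O)C#Cc2ccccc2)c(O)c1OCc1ccccc1
F4 | step 2 | 3,5-dimethoxybenzene-1,2-diol | COc1cc(O)c(O)c(OC)c1
F5 | step 5 | prop-2-en-1-yl 3-phenylprop-2-ynoate | C=CCOC(=O)C#Cc1ccccc1
F6 | step 5 | prop-2-en-1-yl (Z)-3-[2-(benzyloxy)-3,5-dimethoxyphenoxy]-3-phenylprop-2-enoate | C=CCOC(=O)/C=C(\Oc1cc(OC)cc(OC)c1OCc1ccccc1)c1ccccc1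
F7 | step 9 | 8-(benzyloxy)-3-hydroxy-5,7-dimethoxy-2-phenyl-4H-chromen-4-one | COc1cc(OC)c2c(=O)c(O)c(-c3ccccc3)oc2c1OCc1ccccc1
F8 | step 9 | 8-(benzyloxy)-5,7-dimethoxy-3-(methoxymethoxy)-2-phenyl-4H-chromen-4-one | COCOc1c(-c2ccccc2)oc2c(OCc3ccccc3)c(OC)cc(OC)c2c1=O
F9 | step 9 | 8-hydroxy-5,7-dimethoxy-3-(methoxymethoxy)-2-phenyl-4H-chromen-4-one | COCOc1c(-c2ccccc2)oc2c(O)c(OC)cc(OC)c2c1=O
F10 | step 9 | 5,7-dimethoxy-3-(methoxymethoxy)-4-oxo-2-phenyl-4H-chromen-8-yl butanoate | CCCC(=O)Oc1c(OC)cc(OC)c2c(=O)c(OCOC)c(-c3ccccc3)oc12
F11 | step 10 | 5-hydroxy-7-methoxy-4-oxo-2-phenyl-4H-chromen-8-yl butanoate | CCCC(=O)Oc1c(OC)cc(O)c2c(=O)cc(-c3ccccc3)oc12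
F12 | step 10 | 6-hydroxy-4-methoxy-7-oxo-1a-phenyl-1a,7a-dihydro-7H-oxireno[2,3-b]chromen-3-yl butanoate (racemic, cis-fused, one enantiomer drawn) | CCCC(=O)Oc1c(OC)cc(O)c2C(=O)[C@@H]3O[C@]3(c4ccccc4)Oc12
A1 | alternative 1 | methyl 8-(benzyloxy)-3,5,7,9-tetraoxo-9-phenylnonanoate (racemic, enolisable) | COC(=O)CC(=O)CC(=O)CC(=O)C(OCc1ccccc1)C(=O)c1ccccc1
A2 | alternative 1 | 2-(benzyloxy)-1-phenyl-3-(2,4,6-trihydroxyphenyl)propane-1,3-dione (racemic, enolisable) | Oc1cc(O)c(C(=O)C(OCc2ccccc2)C(=O)c2ccccc2)c(O)c1
A3 | alternative 2 | 3-phenyl-1-(2,4,6-trimethoxyphenyl)prop-2-yn-1-one | COc1cc(OC)c(C(=O)C#Cc2ccccc2)c(OC)c1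
A4 | alternative 2 | 3-iodo-5,7-dimethoxy-2-phenyl-4H-chromen-4-one | COc1cc(OC)c2c(=O)c(I)c(-c3ccccc3)oc2c1
A5 | alternative 3 | 3-(benzyloxy)-6-(1-hydroxy-2-methoxy-4-oxocyclobut-2-en-1-yl)-2-phenyl-4H-pyran-4-one (racemic) | COC1=CC(=O)C1(O)c1cc(=O)c(OCc2ccccc2)c(-c2ccccc2)o1
A6 | alternative 3 | 3-(benzyloxy)-5,8-dihydroxy-7-methoxy-2-phenyl-4H-chromen-4-one | COc1cc(O)c2c(=O)c(OCc3ccccc3)c(-c3ccccc3)oc2c1O
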